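The runs were generated by integration for an exercise; scatter was added.

A small charge of starting complex, 0.10 M, has to take up four incoming ligands, and you have two earlier runs to go on.

the same everywhere: starting complex 0.10 M

|  | incoming ligand | remark | time |
|---|---|---|---|
| gamma | 0.11 M | run made earlier |  |
| zeta | 0.54 M | run made earlier |  |
| Monday's | 0.0800 M |  | 10 h |
| Wednesday's | 0.300 M |  | 10 h |
| Sunday's | 0.400 M |  | 10 h |

- gamma (time / h: complex with four exchanged / %, complex with one exchanged / %): 1.33: 4, 7; 3.00: 6, 5; 4.00: 4, 2; 6.00: 3, 3; 8.00: 6, 1; 10.0: 5, 1
- zeta (time / h: complex with four exchanged / %, complex with one exchanged / %): 0.500: 75, 1; 1.50: 89, 0; 3.00: 86, 0; 4.00: 91, 2; 6.00: 86, 0; 8.00: 86, 0; 10.0: 87, 0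

(scatter of a reading: 1.5 percentage points)

- amount of complex with four exchanged at the end, in percent of the starting complex charged, for each flask in turn (Monday's, Wednesday's, Sunday's)

- percentages count the starting complex that a species holds: one side product counts as two
- the earlier runs were read with a standard deviation of 1.5 percentage points
- steps under discussion: complex with two exchanged + incoming ligand -> leaving ligand + complex with three exchanged; complex with one exchanged <-> isomer of the product; incoming ligand -> decomposition product; starting complex + complex with one exchanged -> side product; complex with one exchanged + incoming ligand -> leaving ligand + complex with two exchanged; starting complex + incoming ligand -> leaving ligand + complex with one exchanged; complex with three exchanged + incoming ligand -> leaving ligand + complex with four exchanged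

The zeta run gives the ladder of times. The complex with one exchanged reads 1 % at 0.500 h, the complex with four exchanged reads 89 % at 1.50 h, and its later readings lie between 86 % and 91 %, with 87 % at 10.0 h. If that plateau time scales inversely with the ligand charge, Wednesday's flask needs 2.70 h, less than its 10 h, so I reckon with end states.

The complex with one exchanged is a branch point, as a substrate shared by two enzymes is: it meets ligand or starting complex. With c(starting complex) held fixed, I therefore freeze the loss product, the share of charged complex ending as side product times c(incoming ligand), 0.0702 M as read from zeta, taking everything short of its plateau as side product.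

For Sunday's flask this gives a share of 17.6 %. Each four-exchanged complex costs four ligands and each starting complex held in side product costs half a ligand, so the demand in Sunday's flask is 0.339 M, below its charge, and I expect 82.5 %. For Wednesday's flask the share is 23.4 % and the demand 0.318 M, above the charge. Ligand is then the limiting reagent in Wednesday's flask, and if the remainder stops at three exchanged, I expect 58.5 %. For Monday's flask the same balance gives −0.625 %, which is no amount, so I name no figure.

For Monday's, Wednesday's and Sunday's flask the forecast says 3 %, 37 % and 60 %: “Yield therefore rises steeply and nonlinearly with ligand”. My Wednesday figure stands above its value, and my Sunday figure above its value too.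

The flasks give 2.04 %, 63.4 % and 82.4 %.

    complex with two exchanged + incoming ligand → leaving ligand + complex with three exchanged (k = 0.0260 M⁻¹ s⁻¹)
    complex with one exchanged ⇌ isomer of the product (K = 0.330, k = 0.00120 s⁻¹)
    incoming ligand → decomposition product (k = 5.00 × 10⁻⁷ s⁻¹)
    starting complex + complex with one exchanged → side product (k = 0.0200 M⁻¹ s⁻¹)
    complex with one exchanged + incoming ligand → leaving ligand + complex with two exchanged (k = 0.0180 M⁻¹ s⁻¹)
    starting complex + incoming ligand → leaving ligand + complex with one exchanged (k = 0.0110 M⁻¹ s⁻¹)
    complex with three exchanged + incoming ligand → leaving ligand + complex with four exchanged (k = 0.00700 M⁻¹ s⁻¹)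

With c(starting complex) and c(incoming ligand) as charged, the step to side product runs against the step to complex with two exchanged at a ratio of 0.370 in Wednesday's flask and 0.278 in Sunday's, lower there. Against the loss product of 0.0702 M, the share of side product times the ligand charge comes to 0.0741 M in Wednesday's flask and 0.0704 M in Sunday's.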